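The pitfall in a flask like this is a fitted rate constant carried to many digits when the earlier runs can be reckoned by hand in powers of ten, so I do that first.

common to all: starting material 0.010 M

| run | reagent | remark | time |
|---|---|---|---|
| theta | 6.5 mM | run made earlier |  |
| epsilon | 14 mM | run made earlier |  |
| beta | 31 mM | run made earlier |  |
| spring | 5.00 mM |  | 3.0 min |
| winter | 40.0 mM |  | 3.0 min |
| midnight | 25.0 mM |  | 3.0 min |

| run | time / s | bis adduct / % |
|---|---|---|
| theta | 12.0 | 8.2 |
| theta | 30.0 | 7.9 |
| theta | 60.0 | 8.3 |
| theta | 90.0 | 8.0 |
| theta | 120 | 8.6 |
| epsilon | 10.0 | 43.1 |
| epsilon | 20.0 | 45.8 |
| epsilon | 40.0 | 45.3 |
| epsilon | 60.0 | 45.5 |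
| epsilon | 120 | 44.9 |
| beta | 12.0 | 99.8 |
| beta | 30.0 | 100.1 |
| beta | 60.0 | 99.7 |
| beta | 90.0 | 99.9 |
| beta | 120 | 100.3 |

(scatter of a reading: 0.5 percentage points)

- what is said of bis adduct includes crystals
- crystals is a solid; its amount is given per volume of the solution
- what may be going on: crystals <-> bis adduct; reagent + first product -> bis adduct + by-product; starting material + reagent -> first product + by-product

- which of these holds the largest part of the starting material at the end of spring (bis adduct / starting material / first product)
- which of these holds the largest part of the starting material at the end of winter (bis adduct / starting material / first product)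
- which of these holds the largest part of the starting material at the end of midnight (bis adduct / starting material / first product)
- how much bis adduct is there at the end of midnight, in percent of the starting material charged

On the first rung, seconds, both additions proceed while reagent lasts. In the epsilon run, bis adduct reads 43.1% after 10.0 s and 45.8% after 20.0 s, then 44.9% after 120 s, so that run has stopped earlier than the hold asked for here. In the epsilon run reagent is the limiting reagent, 14 mM against the 20.0 mM that two additions take, and the readings stay level up to 120 s.

The next rung belongs to a surplus S, the reagent charged minus two times the starting material charged. Once starting material is gone, first product decays pseudo-first-order, with reagent close to S. In the beta run S is 11.0 mM, and the reading 99.8% after 12.0 s leaves room for about 1 percentage point of first product, so I take about two powers of ten for that S·t.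

Scaling S·t from beta to midnight, where S is 5.00 mM for 3.0 min, gives 13.6. This is my decade budget, the powers of ten by which the surplus can lower first product during the hold. Beta's early reagent stood above S, so I trust the figure to an order of magnitude. Winter's budget is 54.5, while spring's S is −15.0 mM, which puts it back on the first rung. Crystals get no rung of their own here: the bis adduct as read includes them.

I commit to full conversion to bis adduct in midnight. The forecast gives starting material for spring, bis adduct for winter, bis adduct for midnight and 100% of bis adduct, arguing that “the half-life is under 5 s”.

The flask gives starting material for spring, bis adduct for winter and bis adduct for midnight, with 100% of bis adduct at the end of midnight.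

    crystals ⇌ bis adduct, rate k1*(cs1 - [bis adduct]) while solid is left; crystals form when [bis adduct] > cs1 (solubility = 8.30 mM, k = 1.10 s⁻¹)
    reagent + first product → bis adduct + by-product (k = 38.0 L mol⁻¹ s⁻¹)
    starting material + reagent → first product + by-product (k = 110 L mol⁻¹ s⁻¹)

Midnight's answer has moved by 5 points at 19.5 mM of reagent, where S is −0.481 mM. At 25.0 mM, with a budget of 13.6, first product stands at 0%. A neighbour of midnight charged with 0.015 M of reagent has S of −5.00 mM, so it has no surplus and no budget to spend, and it ends with 42.9% first product and 53.6% bis adduct.

The readings stem from a simulated flask with constants of no real substance.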